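**Analysis of the target**

Eryvarin F (17) is a 4H-chromen-4-one, with benzo ring A fused to pyranone ring C, that carries ring B on C3 through an ether oxygen. It is therefore a 3-aryloxychromone and not an isoflavone. The molecule has no stereocentre, so the problem is one of connectivity and regiochemistry only. Ring A bears a free hydroxyl at C7 flanked by 3-methylbut-2-enyl (prenyl) groups at C6 and C8, with C5 unsubstituted. Ring B is a 2',4'-dihydroxyphenyl unit bound through O1'. The sensitive sites are the two trisubstituted olefins (acid-promoted cyclisation onto the neighbouring 7-OH, attack by electrophiles and oxidants), the electron-rich ring B (air oxidation once unmasked), and C2 of the chromone (conjugate attack by strong nucleophiles with opening of ring C). Three things make the synthesis hard: two prenyl groups must sit at defined positions, the C3–O bond joins an α-carbonyl carbon to an aryl oxygen, and three phenols must be freed at the end beside the prenyl groups. The plan rests on C3 being the central carbon of the O1–C2=C3–C4=O array, a 1,3-dicarbonyl unit with C4 as ketone and C2 at the aldehyde level. By natural polarity C3 is a nucleophile, as is the ring B oxygen it must bond to, so C3 is generated as an electrophilic carbene carbon, and the same event places on C2 the oxygen that becomes O1.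

**Retrosynthetic reasoning**

17 from 16. The three phenols are masked as methoxymethyl ethers, so the last operation cuts only three O–CH2 bonds. These ethers tolerate hydride base, the Grignard reagent, palladium, the peracid and the acid-free gold conditions. Free phenols on ring A or ring B would compete with 12 for the carbene. The forward step must remove the acetals with acid mild enough to leave the prenyl olefins alone.

16 from 15. Ring C is opened at O1–C8a, not at O1–C2. Cutting O1–C2 would require an oxygen on ring A ortho to the ketone during the carbene step, and that oxygen would capture the carbene in a five-membered mode. Cutting O1–C8a lets ring A carry a fluorine that ignores the carbene and later serves as leaving group. The forward reaction is an intramolecular nucleophilic aromatic substitution by the enolate oxygen of 15, activated by the ortho ketone.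

15 from 8, 12 and 13. Two heteroatom bonds are cut at once: C3–O1' to ring B and C2–O. This reduces the whole C2–C3–C4 unit to the terminal ynone 8, joins the two aromatic halves in one convergent step, and sets C2 to the aldehyde level. The forward reaction passes through the gold carbene 14. It must deliver the oxygen of 13 to the alkyne terminus and have 14 captured by the oxygen of 12.

8 from 7, and 7 from 5 and 6. The C3–C4 bond is cut between the carbonyl carbon and the alkyne. An aldehyde and an ethynyl Grignard reagent are the simplest pair for this bond. The racemic carbinol centre of 7 disappears on oxidation.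

5 from 3 and 4, 3 from 2, 2 from 1. Both aryl–prenyl bonds (C6–C1'' and C8–C1'') are cut together. Their positions are the two carbons ortho to the C7 oxygen, exactly where a para-formyl phenol is iodinated. Commercial 1 already holds the fluorine, the C7 oxygen and the future C4 carbon in the right relationship. Double Stille coupling with the prenylstannane 4 then installs both side chains.

12 from 11, 11 from 10, 10 from 9. The C1'–O bond of ring B is traced to an aryl–formyl bond. Peracid oxidation of the protected aldehyde 10 converts the formyl carbon into the formate 11, whose cleavage leaves the single free phenol exactly where the ether link is required.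

**Alternatives that were turned down**

Alternative 1: Ring A is disconnected at C7–C8, C4a–C8a and C6–C7.
- Key step: (2E)-7-methylocta-2,6-dienoyl chloride A2 is dehydrochlorinated by a tertiary amine to a vinylketene. This combines with the siloxyalkyne triisopropyl[(5-methylhex-4-en-1-ynyl)oxy]silane A3 by [2+2] addition, four-electron ring opening and six-electron closure. The product is 2,6-bis(3-methylbut-2-enyl)-3-(triisopropylsilyloxy)phenol A1.
- For: both prenyl groups arrive inside the fragments, so their positions are fixed by the mechanism and no allyl-transfer regiochemistry arises. On this point it is stronger than the chosen route. The two ring oxygens also emerge differentiated.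
- Against: it builds from acyclic pieces a benzene ring that is commercially available already oxygenated and fluorinated. A3 needs its own multistep preparation. After A1, C4a is still a C–H, and the C2–C3–C4 unit, the C3–O bond and ring C all remain to be made, so the hard bond is untouched.
- Comparison: the chosen route reaches the equivalent diprenyl ring A (compound 5) in three steps and solves C3–O in its key step, at the price of one palladium coupling whose regiochemistry has to be watched.

Alternative 2: Ring A is disconnected at C4a–C8a and C5–C6.
- Key step: the diene 1-methoxy-7-methyl-2-(3-methylbut-2-enyl)-1,3-bis(trimethylsilyloxy)octa-1,3,6-triene A5 adds in a Diels–Alder reaction to the ynone 1-[2,4-bis(methoxymethoxy)phenoxy]but-3-yn-2-one A6. Loss of methanol and desilylation aromatise the adduct to 2-[2,4-bis(methoxymethoxy)phenoxy]-1-[2,4-dihydroxy-3,5-bis(3-methylbut-2-enyl)phenyl]ethanone A4. Formylation of the methylene group with cyclodehydration, then deprotection, would finish the synthesis.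
- For: the C3–O bond is made at the sp3 stage by simple phenoxide alkylation, and the end game from A4 is the classical 3-aryloxychromone synthesis. On precedent for this bond and for ring C closure it is stronger than the chosen route, and it needs no fluorine leaving group.
- Against: A5 is tetrasubstituted with an alkyl group on the reacting terminus, so the cycloaddition would need heating. Under heat the enolisable A6 is likely to isomerise or polymerise, and open-chain Michael adducts would compete. A5 and A6 each need about four steps, and A4 exposes a free diprenyl resorcinol to the later base and acid.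
- Comparison: step counts are similar. The chosen route offers two robustly made partners and one convergent step that also sets the C2 oxidation level, so only the carbene capture remains uncertain.

Alternative 3: Ring B is disconnected at C2'–C3', C4'–C5' and C1'–C2'.
- Key step: (2E)-4-{[6,8-bis(3-methylbut-2-enyl)-4-oxo-7-(triisopropylsilyloxy)chromen-3-yl]oxy}but-2-enoyl chloride A8 is dehydrochlorinated to a vinylketene bearing the chromonyloxy group at its terminus. This combines with (ethynyloxy)triisopropylsilane A9 by [2+2] addition, ring opening and six-electron closure. The product is 3-[2-hydroxy-4-(triisopropylsilyloxy)phenoxy]-6,8-bis(3-methylbut-2-enyl)-7-(triisopropylsilyloxy)chromen-4-one A7, which fluoride would desilylate to 17.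
- For: the C3–O bond would come from plain O-alkylation of a chromone with a hydroxyl on C3, and the final deprotection is non-acidic, which is kinder to the prenyl groups than acetal cleavage. On that point it is stronger.
- Against: the key step is spent on the simplest part of the molecule, since ring B is available from 9 in two steps. A8 presupposes a long linear synthesis of the fully decorated chromone. The ketene would have to choose A9 over two prenyl olefins and the chromone on the most advanced intermediate.
- Comparison: the chosen route is convergent and several steps shorter, and its acid deprotection has a non-acidic fallback.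

Key step: step 8

Assumption: the cationic gold carbene 14 is written without its NTf2 counter-ion, and 15 is written as the chelated enol tautomer of the ketoaldehyde, which is expected to predominate.

**Route**

Step 1
Reactants: 1 2-fluoro-4-hydroxybenzaldehyde
Product: 2 2-fluoro-4-hydroxy-3,5-diiodobenzaldehyde
Conditions: NIS (2.2 equiv), TsOH·H2O (10 mol %), MeCN, rt
Reagents that add atoms: N-iodosuccinimide, O=C1CCC(=O)N1I
Why: Electrophilic aromatic iodination; the hydroxyl directs to its two ortho positions C3 and C5, which are also ortho and para to fluorine, while C6 is meta to the hydroxyl and deactivated by the formyl group.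

Step 2
Reactants: 2 2-fluoro-4-hydroxy-3,5-diiodobenzaldehyde
Product: 3 2-fluoro-3,5-diiodo-4-(methoxymethoxy)benzaldehyde
Conditions: NaH (1.2 equiv), MOMCl (1.3 equiv), THF, 0 °C → rt
Reagents that add atoms: chloromethyl methyl ether, COCCl
Why: Williamson-type O-alkylation of the acidic phenoxide with a small, very reactive α-chloro ether, which should overcome the flanking iodines; the phenoxide deactivates the ring, so the fluorine is not displaced.

Step 3
Reactants: 3 2-fluoro-3,5-diiodo-4-(methoxymethoxy)benzaldehyde; 4 tributyl(3-methylbut-2-enyl)stannane
Product: 5 2-fluoro-4-(methoxymethoxy)-3,5-bis(3-methylbut-2-enyl)benzaldehyde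
Conditions: Pd(PPh3)4 (10 mol %), 4 (2.6 equiv), DMF, 95 °C, degassed
Reagents that add atoms: none
Why: Double Stille coupling; zerovalent palladium inserts into both C–I bonds, the allyl group is transferred from tin, and reductive elimination at the less substituted allyl terminus should give the linear prenyl groups. Aldehyde, aryl fluoride and acetal are inert under these neutral conditions.

Step 4
Reactants: 5 2-fluoro-4-(methoxymethoxy)-3,5-bis(3-methylbut-2-enyl)benzaldehyde; 6 ethynylmagnesium bromide
Product: 7 1-[2-fluoro-4-(methoxymethoxy)-3,5-bis(3-methylbut-2-enyl)phenyl]prop-2-yn-1-ol (racemic)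
Conditions: 6 (1.5 equiv), THF, 0 °C; then sat. aq. NH4Cl
Reagents that add atoms: none
Why: 1,2-Addition of an alkynyl Grignard reagent to the aldehyde, much faster at 0 °C than attack at the fluorinated carbon; the new carbinol centre is racemic and is removed in step 5.

Step 5
Reactants: 7 1-[2-fluoro-4-(methoxymethoxy)-3,5-bis(3-methylbut-2-enyl)phenyl]prop-2-yn-1-ol
Product: 8 1-[2-fluoro-4-(methoxymethoxy)-3,5-bis(3-methylbut-2-enyl)phenyl]prop-2-yn-1-one
Conditions: activated MnO2 (15 equiv), CH2Cl2, rt
Reagents that add atoms: none
Why: Selective oxidation of a doubly activated (benzylic and propargylic) alcohol by MnO2, which leaves the prenyl olefins and the acetal alone; the ynone should be used soon after filtration.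

Step 6
Reactants: 9 2,4-dihydroxybenzaldehyde
Product: 10 2,4-bis(methoxymethoxy)benzaldehyde
Conditions: NaH (2.5 equiv), MOMCl (2.6 equiv), DMF, 0 °C → rt
Reagents that add atoms: chloromethyl methyl ether, COCCl
Why: Double O-alkylation of the bis-phenoxide; full deprotonation with hydride breaks the hydrogen bond of the ortho hydroxyl to the aldehyde, so both oxygens are protected.

Step 7
Reactants: 10 2,4-bis(methoxymethoxy)benzaldehyde
Product: 12 2,4-bis(methoxymethoxy)phenol, via 2,4-bis(methoxymethoxy)phenyl formate 11 (not isolated)
Conditions: mCPBA (1.3 equiv), CH2Cl2, 0 °C → rt; then MeOH, K2CO3 (3 equiv), rt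
Reagents that add atoms: 3-chloroperoxybenzoic acid, O=C(OO)c1cccc(Cl)c1
Why: Baeyer–Villiger oxidation; the electron-rich aryl group with ortho and para alkoxy donors migrates in preference to hydride, giving the formate, and base-mediated methanolysis then frees the phenol. The acetals tolerate the weak carboxylic acid.

Step 8
Reactants: 8 1-[2-fluoro-4-(methoxymethoxy)-3,5-bis(3-methylbut-2-enyl)phenyl]prop-2-yn-1-one; 12 2,4-bis(methoxymethoxy)phenol; 13 8-methylquinoline N-oxide
Product: 15 (2E)-2-[2,4-bis(methoxymethoxy)phenoxy]-1-[2-fluoro-4-(methoxymethoxy)-3,5-bis(3-methylbut-2-enyl)phenyl]-3-hydroxyprop-2-en-1-one, via the formyl keto gold carbene 14 (not isolated)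
Conditions: (Ph3P)AuNTf2 (5 mol %), 12 (3 equiv), 4 Å MS, ClCH2CH2Cl, rt; 13 (1.3 equiv) added over 6 h
Reagents that add atoms: none
Why: Proposed new method: (Ph3P)AuNTf2 π-activates the terminal ynone 8, whose carbonyl polarises the triple bond so that the oxygen of 13 adds in conjugate fashion to the unhindered terminal carbon; N–O heterolysis in the resulting vinylgold species expels 8-methylquinoline and leaves the monovalent gold carbene 14 at the future C3, flanked by the ketone and the new formyl group. The oxygen of phenol 12 adds to this strongly electrophilic carbene, and proton transfer with protodeauration releases the 2-aryloxy ketoaldehyde, which rests as the chelated enol 15. The closest known reaction types are the gold-catalysed N-oxide oxidation of ynones to β-dicarbonyl α-gold carbenes and the intermolecular O–H trapping of α-oxo gold carbenes made from terminal alkynes; combining them on a terminal ynone with a phenol as third component is the extrapolation. No ring is closed and no stereocentre is formed; the enol geometry is set thermodynamically by the internal hydrogen bond. The step needs oxygen delivery to the alkyne terminus, which the ynone polarisation and the free terminal position secure, and capture of 14 by the phenol oxygen rather than by a second N-oxide, a prenyl olefin or a ring carbon of 12. Excess 12 and slow addition of 13 keep the phenol the dominant nucleophile, both prenyl chains are meta to the acyl group and cannot reach the carbene, and the ortho fluorine cannot intercept it as an ortho oxygen would. The hindered 8-methylquinoline does not bind gold, so no acid additive is needed and the three acetals survive. Because 15 is far more acidic than 12, extraction into aqueous NaHCO3 and careful re-acidification should remove the excess phenol before step 9.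

Step 9
Reactants: 15 (2E)-2-[2,4-bis(methoxymethoxy)phenoxy]-1-[2-fluoro-4-(methoxymethoxy)-3,5-bis(3-methylbut-2-enyl)phenyl]-3-hydroxyprop-2-en-1-one
Product: 16 3-[2,4-bis(methoxymethoxy)phenoxy]-7-(methoxymethoxy)-6,8-bis(3-methylbut-2-enyl)chromen-4-one
Conditions: K2CO3 (2 equiv), DMF, 70 °C
Reagents that add atoms: none
Why: Intramolecular nucleophilic aromatic substitution (addition–elimination); the enolate oxygen on C2, cis to the aroyl group, attacks C8a, whose fluoride is activated by the ortho ketone, and a six-membered ring forms. Acetals and prenyl groups are stable to carbonate.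

Step 10
Reactants: 16 3-[2,4-bis(methoxymethoxy)phenoxy]-7-(methoxymethoxy)-6,8-bis(3-methylbut-2-enyl)chromen-4-one
Product: 17 eryvarin F, 3-(2,4-dihydroxyphenoxy)-7-hydroxy-6,8-bis(3-methylbut-2-enyl)chromen-4-one
Conditions: 3 M aq. HCl, MeOH, 40 °C, under Ar
Reagents that add atoms: none
Why: Acid-catalysed transacetalisation of the three aryl methoxymethyl ethers to methanol; dilute acid at mild temperature should be slower to protonate the trisubstituted olefins than to cleave the acetals, and inert gas protects the freed ring B.

**Compound list**

1 | 2-fluoro-4-hydroxybenzaldehyde | O=Cc1ccc(O)cc1F | starting material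
2 | 2-fluoro-4-hydroxy-3,5-diiodobenzaldehyde | O=Cc1cc(I)c(O)c(I)c1F | intermediate
3 | 2-fluoro-3,5-diiodo-4-(methoxymethoxy)benzaldehyde | O=Cc1cc(I)c(OCOC)c(I)c1F | intermediate
4 | tributyl(3-methylbut-2-enyl)stannane | CC(C)=CC[Sn](CCCC)(CCCC)CCCC | starting material
5 | 2-fluoro-4-(methoxymethoxy)-3,5-bis(3-methylbut-2-enyl)benzaldehyde | O=Cc1cc(CC=C(C)C)c(OCOC)c(CC=C(C)C)c1F | intermediate
6 | ethynylmagnesium bromide | C#C[Mg]Br | starting material
7 | 1-[2-fluoro-4-(methoxymethoxy)-3,5-bis(3-methylbut-2-enyl)phenyl]prop-2-yn-1-ol (racemic) | C#CC(O)c1cc(CC=C(C)C)c(OCOC)c(CC=C(C)C)c1F | intermediate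
8 | 1-[2-fluoro-4-(methoxymethoxy)-3,5-bis(3-methylbut-2-enyl)phenyl]prop-2-yn-1-one | C#CC(=O)c1cc(CC=C(C)C)c(OCOC)c(CC=C(C)C)c1F | intermediate
9 | 2,4-dihydroxybenzaldehyde | O=Cc1ccc(O)cc1O | starting material
10 | 2,4-bis(methoxymethoxy)benzaldehyde | O=Cc1ccc(OCOC)cc1OCOC | intermediate
11 | 2,4-bis(methoxymethoxy)phenyl formate (not isolated) | O=COc1ccc(OCOC)cc1OCOC | intermediate
12 | 2,4-bis(methoxymethoxy)phenol | COCOc1ccc(O)c(OCOC)c1 | intermediate
13 | 8-methylquinoline N-oxide | Cc1cccc2ccc[n+]([O-])c12 | starting material
14 | {1-[2-fluoro-4-(methoxymethoxy)-3,5-bis(3-methylbut-2-enyl)phenyl]-1,3-dioxopropan-2-ylidene}(triphenylphosphine)gold cation, the formyl keto gold carbene (not isolated) | O=CC(=[Au][P+](c1ccccc1)(c1ccccc1)c1ccccc1)C(=O)c1cc(CC=C(C)C)c(OCOC)c(CC=C(C)C)c1F | intermediate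
15 | (2E)-2-[2,4-bis(methoxymethoxy)phenoxy]-1-[2-fluoro-4-(methoxymethoxy)-3,5-bis(3-methylbut-2-enyl)phenyl]-3-hydroxyprop-2-en-1-one | O/C=C(\C(=O)c1cc(CC=C(C)C)c(OCOC)c(CC=C(C)C)c1F)Oc1ccc(OCOC)cc1OCOC | intermediate
16 | 3-[2,4-bis(methoxymethoxy)phenoxy]-7-(methoxymethoxy)-6,8-bis(3-methylbut-2-enyl)chromen-4-one | COCOc1ccc(Oc2coc3c(CC=C(C)C)c(OCOC)c(CC=C(C)C)cc3c2=O)c(OCOC)c1 | intermediate
17 | eryvarin F, 3-(2,4-dihydroxyphenoxy)-7-hydroxy-6,8-bis(3-methylbut-2-enyl)chromen-4-one | CC(C)=CCc1cc2c(=O)c(Oc3ccc(O)cc3O)coc2c(CC=C(C)C)c1O | target

**Step count and risks**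

Total step count: 10. Longest linear sequence: 8 steps (steps 1 to 5, then 8, 9 and 10); the ring B branch contributes steps 6 and 7.

Step 8 (key step, proposed new method). The most likely failure is loss of chemoselectivity at the carbene: a second molecule of 13 oxidises 14 further, or the phenol adds in conjugate fashion to the gold-activated ynone before oxygen transfer. Attack of the carbene on the ring carbon ortho to the hydroxyl of 12 is a further risk. The cause is that a carbene between two acyl groups is extremely electrophilic, while the N-oxide is the strongest nucleophile present and phenols are good Michael donors. The fallback uses known chemistry and sets out from 5 and 12. Corey–Chaykovsky epoxidation of 5 (trimethylsulfonium iodide, NaH, DMSO–THF) would give 2-[2-fluoro-4-(methoxymethoxy)-3,5-bis(3-methylbut-2-enyl)phenyl]oxirane F1. Opening at the terminal carbon by the phenoxide of 12 (Cs2CO3, DMF, 80 °C) would give 2-[2,4-bis(methoxymethoxy)phenoxy]-1-[2-fluoro-4-(methoxymethoxy)-3,5-bis(3-methylbut-2-enyl)phenyl]ethanol F2. Dess–Martin oxidation would give 2-[2,4-bis(methoxymethoxy)phenoxy]-1-[2-fluoro-4-(methoxymethoxy)-3,5-bis(3-methylbut-2-enyl)phenyl]ethanone F3. Claisen formylation of F3 (ethyl formate, NaH, THF) and mild acidification returns to the route at 15.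

Step 3. The likely failures are allyl transfer through the γ-carbon, giving a 1,1-dimethylallyl group, and slow coupling with protodeiodination at the iodide between fluorine and the acetal, which is the more hindered site. The fallback sets out from 3. Stille coupling with allyltributylstannane (Pd(PPh3)4, DMF), where no allylic regiochemistry arises, would give 2-fluoro-4-(methoxymethoxy)-3,5-bis(prop-2-enyl)benzaldehyde F4. Double cross-metathesis of F4 with 2-methylbut-2-ene using the second-generation Grubbs catalyst RuCl2(=CHPh)(PCy3)(H2IMes) returns to the route at 5.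

Step 10. The likely failures are acid-promoted cyclisation of a prenyl group onto the freed 7-hydroxyl to a chroman, or Markovnikov addition of methanol to an olefin, because the tertiary cation is easily reached. Oxidation of the unmasked ring B is a further risk. The fallback sets out from 16 and avoids Brønsted acid. Treatment with TMSOTf and 2,2'-bipyridyl in CH2Cl2 at 0 °C transfers the methoxymethyl groups to the pyridine nitrogen and would give 3-[2,4-bis(trimethylsilyloxy)phenoxy]-6,8-bis(3-methylbut-2-enyl)-7-(trimethylsilyloxy)chromen-4-one F5. Hydrolysis of F5 with water returns to the route at 17.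

**Further compounds**

F1 | step 8 | 2-[2-fluoro-4-(methoxymethoxy)-3,5-bis(3-methylbut-2-enyl)phenyl]oxirane (racemic) | COCOc1c(CC=C(C)C)cc(C2CO2)c(F)c1CC=C(C)C
F2 | step 8 | 2-[2,4-bis(methoxymethoxy)phenoxy]-1-[2-fluoro-4-(methoxymethoxy)-3,5-bis(3-methylbut-2-enyl)phenyl]ethanol (racemic) | COCOc1ccc(OCC(O)c2cc(CC=C(C)C)c(OCOC)c(CC=C(C)C)c2F)c(OCOC)c1
F3 | step 8 | 2-[2,4-bis(methoxymethoxy)phenoxy]-1-[2-fluoro-4-(methoxymethoxy)-3,5-bis(3-methylbut-2-enyl)phenyl]ethanone | COCOc1ccc(OCC(=O)c2cc(CC=C(C)C)c(OCOC)c(CC=C(C)C)c2F)c(OCOC)c1
F4 | step 3 | 2-fluoro-4-(methoxymethoxy)-3,5-bis(prop-2-enyl)benzaldehyde | O=Cc1cc(CC=C)c(OCOC)c(CC=C)c1F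
F5 | step 10 | 3-[2,4-bis(trimethylsilyloxy)phenoxy]-6,8-bis(3-methylbut-2-enyl)-7-(trimethylsilyloxy)chromen-4-one | CC(C)=CCc1cc2c(=O)c(Oc3ccc(O[Si](C)(C)C)cc3O[Si](C)(C)C)coc2c(CC=C(C)C)c1O[Si](C)(C)C
A1 | alternative 1 | 2,6-bis(3-methylbut-2-enyl)-3-(triisopropylsilyloxy)phenol | CC(C)=CCc1ccc(O[Si](C(C)C)(C(C)C)C(C)C)c(CC=C(C)C)c1O
A2 | alternative 1 | (2E)-7-methylocta-2,6-dienoyl chloride | CC(C)=CCC/C=C/C(=O)Cl
A3 | alternative 1 | triisopropyl[(5-methylhex-4-en-1-ynyl)oxy]silane | CC(C)=CCC#CO[Si](C(C)C)(C(C)C)C(C)C
A4 | alternative 2 | 2-[2,4-bis(methoxymethoxy)phenoxy]-1-[2,4-dihydroxy-3,5-bis(3-methylbut-2-enyl)phenyl]ethanone | COCOc1ccc(OCC(=O)c2cc(CC=C(C)C)c(O)c(CC=C(C)C)c2O)c(OCOC)c1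
A5 | alternative 2 | 1-methoxy-7-methyl-2-(3-methylbut-2-enyl)-1,3-bis(trimethylsilyloxy)octa-1,3,6-triene | COC(O[Si](C)(C)C)=C(CC=C(C)C)C(O[Si](C)(C)C)=CCC=C(C)C
A6 | alternative 2 | 1-[2,4-bis(methoxymethoxy)phenoxy]but-3-yn-2-one | C#CC(=O)COc1ccc(OCOC)cc1OCOC
A7 | alternative 3 | 3-[2-hydroxy-4-(triisopropylsilyloxy)phenoxy]-6,8-bis(3-methylbut-2-enyl)-7-(triisopropylsilyloxy)chromen-4-one | CC(C)=CCc1cc2c(=O)c(Oc3ccc(O[Si](C(C)C)(C(C)C)C(C)C)cc3O)coc2c(CC=C(C)C)c1O[Si](C(C)C)(C(C)C)C(C)C
A8 | alternative 3 | (2E)-4-{[6,8-bis(3-methylbut-2-enyl)-4-oxo-7-(triisopropylsilyloxy)chromen-3-yl]oxy}but-2-enoyl chloride | O=C(Cl)/C=C/COc1coc2c(CC=C(C)C)c(O[Si](C(C)C)(C(C)C)C(C)C)c(CC=C(C)C)cc2c1=O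
A9 | alternative 3 | (ethynyloxy)triisopropylsilane | C#CO[Si](C(C)C)(C(C)C)C(C)C
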